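## Retrosynthetic overview

1. Numbering (germacranolide): C1 hemiketal carbon; C2, C3 ring CH2; C4 ring C(CH3)–O; C5=C6 enol-lactone alkene; C7=C11 butenolide alkene; C8 CH(OH); C9 CH2; C10 C(CH3)(OAc); C12 lactone C=O; C13 CH2OAc. The target is (1S,4R,5E,8R,10S).
2. End game: the (5E)-ylidenebutenolide is carried as a 2,3,4-trisubstituted furan (C6, C7, C11, C12, O) and unmasked late by singlet-oxygen oxidation and dehydration inside the ring; the O8 silyl ether is removed last.
3. Key disconnection C1–C10. The enabling feature is that C1 is the hemiketal carbon of the 2-hydroxytetrahydrofuran ring O–C1–C2–C3–C4: a ketone masked by the C4 oxygen and lying 1,2 to the C10 carbinol. Opening the hemiketal gives a ten-membered α-ketol; retro-benzoin gives a C1 aldehyde (stored as the γ-lactol on O4) and a C10 methyl ketone.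
4. The keto lactol comes from a bis-olefin by double oxidative cleavage; C5–C6 by opening an (R)-epoxide (C4 from (S)-2-methylglycidol) with the C6-metallated furan; C8 by Keck methallylation of a furan-3-carbaldehyde made from furan-3,4-diyldimethanol.
5. Ring order: furan (bought) → ten-membered carbocycle and oxygen-bridging tetrahydrofuran together (key step) → butenolide from the furan.

Key step: step 10

Remark: in step 10 the enantiomer of the aminoindanol-derived triazolium precatalyst that is matched to the (8R) substrate is assumed; both enantiomers derive from the two commercial cis-1-amino-2-indanols.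

## Route

Step 1
Reactants: 1 (S)-2-methylglycidol
Product: 2 (2R)-2-methylhex-5-ene-1,2-diol
Conditions: allylMgCl (3 equiv), CuI (10 mol%), THF, −30 → 0 °C; H2O
Reagents that add atoms: allylmagnesium chloride C=CC[Mg]Cl
Why: Copper-catalysed Grignard opening of the epoxide at its CH2 terminus (SN2) after deprotonation of the hydroxyl; no bond to the quaternary carbon is broken, so the configuration of 1 becomes the (R) C4 carbinol.

Step 2
Reactants: 2 (2R)-2-methylhex-5-ene-1,2-diol
Product: 4 (2R)-2-(but-3-en-1-yl)-2-methyloxirane, via primary tosylate 3 (not isolated)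
Conditions: NaH (2.2 equiv), THF, 0 °C; 1-(4-methylbenzenesulfonyl)imidazole, 0 °C → rt
Reagents that add atoms: none
Why: One-pot Williamson epoxide closure: the primary alkoxide is sulfonylated selectively and the tertiary alkoxide displaces the tosylate at CH2, leaving the C4 stereocentre untouched.

Step 3
Reactants: 5 furan-3,4-diyldimethanol
Product: 6 [4-(triethylsilyloxymethyl)furan-3-yl]methanol
Conditions: NaH (1.0 equiv), THF, 0 °C → rt; Et3SiCl (1.0 equiv)
Reagents that add atoms: chlorotriethylsilane CC[Si](Cl)(CC)CC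
Why: Monosilylation of a symmetric diol through its monosodium alkoxide differentiates the two furylmethyl positions (future C8 and C13).

Step 4
Reactants: 6 [4-(triethylsilyloxymethyl)furan-3-yl]methanol
Product: 7 4-(triethylsilyloxymethyl)furan-3-carbaldehyde
Conditions: MnO2 (excess), CH2Cl2, rt
Reagents that add atoms: none
Why: MnO2 oxidation of an activated (furylic) primary alcohol stops at the aldehyde and spares the silyl ether.

Step 5
Reactants: 7 4-(triethylsilyloxymethyl)furan-3-carbaldehyde
Product: 8 (1R)-3-methyl-1-[4-(triethylsilyloxymethyl)furan-3-yl]but-3-en-1-ol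
Conditions: (R)-BINOL (20 mol%), Ti(OiPr)4 (20 mol%), 4 Å MS, CH2Cl2; tributyl(2-methylallyl)stannane, −20 °C; aq. NaHCO3
Reagents that add atoms: tributyl(2-methylallyl)stannane CCCC[Sn](CCCC)(CCCC)CC(C)=C
Why: Keck asymmetric allylation: the (R)-BINOL–titanium Lewis acid should direct Re-face addition of the methallyl group to the aryl-type aldehyde and so set C8 as R (catalyst control).

Step 6
Reactants: 8 (1R)-3-methyl-1-[4-(triethylsilyloxymethyl)furan-3-yl]but-3-en-1-ol; 4 (2R)-2-(but-3-en-1-yl)-2-methyloxirane
Product: 10 (2R)-1-{3-[(1R)-1-hydroxy-3-methylbut-3-en-1-yl]-4-(triethylsilyloxymethyl)furan-2-yl}-2-methylhex-5-en-2-ol, via dilithio species 9 (not isolated)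
Conditions: n-BuLi (2.2 equiv), THF, −78 → 0 °C; MgBr2·OEt2, −40 °C; CuI (20 mol%), 4, −40 °C → rt; H2O
Reagents that add atoms: none
Why: Alkoxide-directed α-lithiation of the furan should place the metal at C6 (next to the carbinol-bearing carbon, not at C12 beside the poorly coordinating silyloxymethyl group), and copper-catalysed SN2 opening of epoxide 4 at CH2 then forms C5–C6 while carrying the C4 stereocentre in unchanged.

Step 7
Reactants: 10 the furyl diol of step 6
Product: 11 8-O-tert-butyldimethylsilyl ether of 10 (C4 hydroxyl free)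
Conditions: TBSOTf (1.1 equiv), 2,6-lutidine, CH2Cl2, −78 °C
Reagents that add atoms: tert-butyldimethylsilyl triflate CC(C)(C)[Si](C)(C)OS(=O)(=O)C(F)(F)F
Why: Silyl triflate silylation at −78 °C discriminates the secondary C8 hydroxyl from the tertiary C4 hydroxyl on steric grounds.

Step 8
Reactants: 11 the bis-silyl ether of step 7
Product: 12 (2R)-1-{3-[(1R)-1-(tert-butyldimethylsilyloxy)-3-methylbut-3-en-1-yl]-4-(hydroxymethyl)furan-2-yl}-2-methylhex-5-en-2-ol
Conditions: HF·pyridine, pyridine, THF, 0 °C
Reagents that add atoms: none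
Why: Buffered fluoride cleaves the primary triethylsilyl ether much faster than the hindered secondary tert-butyldimethylsilyl ether.

Step 9
Reactants: 12 the bis-olefin diol of step 8
Product: 14 (4R)-4-(tert-butyldimethylsilyloxy)-4-[4-(hydroxymethyl)-2-{[(2R)-5-hydroxy-2-methyloxolan-2-yl]methyl}furan-3-yl]butan-2-one (lactol anomers), via bis-diol 13 (not isolated)
Conditions: OsO4 (2 mol%), NaIO4 (5 equiv), 2,6-lutidine, dioxane/H2O 3:1, rt
Reagents that add atoms: osmium tetroxide O=[Os](=O)(=O)=O; sodium periodate [Na+].[O-]I(=O)(=O)=O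
Why: Lemieux–Johnson oxidation (catalytic dihydroxylation, periodate glycol cleavage) unveils the C1 aldehyde and the C10 methyl ketone in one operation, the terminal alkenes being osmylated much faster than the aromatic furan, and the γ-hydroxy aldehyde closes to the lactol on O4.

Step 10
Reactants: 14 the keto lactol of step 9
Product: 16 furan-fused (1S,4R,8R,10S)-11-oxabicyclo[6.2.1]undecane hemiketal (1-OH; 10-OH; 13-OH; 8-OTBS), via ten-membered α-ketol 15 (not isolated)
Conditions: aminoindanol-derived N-pentafluorophenyl triazolium tetrafluoroborate (20 mol%), Et3N (20 mol%), 4 Å MS, toluene, 40 °C; 14 added over 12 h to a final 2 mM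
Reagents that add atoms: none
Why: Proposed new method: the triazolylidene adds to the small equilibrium share of open γ-hydroxy aldehyde of lactol 14 and proton transfer gives the Breslow enaminol, whose C1 attacks the C10 methyl ketone (10-exo-trig closure of the carbocycle, C1–C10 bond); loss of the carbene gives α-ketol 15, which the C4 hydroxyl should capture at once by transannular 5-exo-trig hemiketalisation (O4–C1 bond, tetrahydrofuran ring) to give the 11-oxabicyclo[6.2.1]undecane core. The closest known reaction type is the carbene-catalysed intramolecular crossed aldehyde–ketone benzoin cyclisation to five- and six-membered tertiary α-ketols; what is new is the ten-membered ring and the coupling to hemiketal capture. C10 (S) is set in the C–C bond-forming event under reagent control by the chiral triazolium, whose enaminol O–H···O=C10 hydrogen bond fixes the ketone face, helped by the outward placement of C8–OTBS on the furan-fused ring; C1 (S) is not free, because with C4 fixed as R only this hemiketal can span the bridge. The step needs cross-benzoin over homo-benzoin and cyclisation over oligomerisation: every competing aldehyde–aldehyde adduct stays reversible while the cross adduct is drained into the bridged hemiketal, the aldehyde is stored as the lactol and fed slowly at high dilution, and the furan holds the two reacting arms cis on a rigid edge. Because the butenolide is masked as the furan no Michael acceptor is present, so Stetter-type conjugate addition cannot compete, and Et3N is too weak a base to eliminate the β-silyloxy ketone.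

Step 11
Reactants: 16 the macrocyclic hemiketal triol of step 10
Product: 18 10,13-di-O-acetate of 16 (1-OH free; 8-OTBS), via 1,10,13-triacetate 17 (not isolated)
Conditions: Ac2O (8 equiv), Et3N, DMAP (1 equiv), CH2Cl2, 40 °C; concentrate; H2NNH2·AcOH, DMF, 0 °C → rt
Reagents that add atoms: acetic anhydride CC(=O)OC(C)=O
Why: DMAP-catalysed acetylation should cover the primary C13 and tertiary C10 hydroxyls (the neighbouring hemiketal oxygen can relay the acetyl group through a five-membered orthoester), and the hydrazinolysis known to be selective for anomeric-type acetates then frees only the C1 ketal acetate.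

Step 12
Reactants: 18 the furan bis-acetate of step 11
Product: 20 6-hydroxybutenolide (C12 lactone carbonyl; C7=C11; C6 hemiketal as epimer mixture), via furan endoperoxide 19 (not isolated)
Conditions: O2, tetraphenylporphyrin (1 mol%), iPr2NEt (3 equiv), CH2Cl2, −78 °C, visible light; warm to rt
Reagents that add atoms: dioxygen O=O
Why: [4+2] cycloaddition of singlet oxygen to the furan and base-induced Kornblum–DeLaMare fragmentation of the endoperoxide (removal of its only bridgehead hydrogen, at C12) should give the γ-hydroxybutenolide with the carbonyl at C12; the new C6 centre is destroyed in the next step.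

Step 13
Reactants: 20 the 6-hydroxybutenolide of step 12
Product: 22 8-O-tert-butyldimethylsilyl ether of the target, via C6 mesylate 21 (not isolated)
Conditions: MsCl (1.3 equiv), iPr2NEt (4 equiv), CH2Cl2, −40 → 0 °C
Reagents that add atoms: none
Why: Sulfonylation of the acidic pseudo-acid hydroxyl at C6 and base-mediated loss of methanesulfonate together with a C5 hydrogen (dehydration of a γ-hydroxybutenolide to a γ-ylidenebutenolide); the tetrahydrofuran-bridged ten-membered ring should allow only the cis-in-ring, that is 5E, double bond.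

Step 14
Reactants: 22 the silyl ether of step 13
Product: 23 target, (1S,4R,5E,8R,10S)-10,13-diacetoxy-1,8-dihydroxy-1,4-epoxygermacra-5,7(11)-dien-12,6-olide (CNP0203479.1)
Conditions: 48% aq. HF, MeCN, 0 °C → rt
Reagents that add atoms: none
Why: Acidic fluoride desilylation, free of nucleophilic amines, should spare both acetates, the hemiketal and the nucleophile-sensitive α-(acetoxymethyl)ylidenebutenolide.

## Compound list

1 | (S)-2-methylglycidol | OC[C@@]1(C)CO1 | starting material
2 | (2R)-2-methylhex-5-ene-1,2-diol | OC[C@@](O)(C)CCC=C | intermediate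
3 | (2R)-2-hydroxy-2-methylhex-5-en-1-yl 4-methylbenzenesulfonate (not isolated) | Cc1ccc(cc1)S(=O)(=O)OC[C@@](O)(C)CCC=C | intermediate
4 | (2R)-2-(but-3-en-1-yl)-2-methyloxirane | O1C[C@@]1(C)CCC=C | intermediate
5 | furan-3,4-diyldimethanol | OCc1cocc1CO | starting material
6 | [4-(triethylsilyloxymethyl)furan-3-yl]methanol | CC[Si](CC)(CC)OCc1cocc1CO | intermediate
7 | 4-(triethylsilyloxymethyl)furan-3-carbaldehyde | CC[Si](CC)(CC)OCc1cocc1C=O | intermediate
8 | (1R)-3-methyl-1-[4-(triethylsilyloxymethyl)furan-3-yl]but-3-en-1-ol | CC[Si](CC)(CC)OCc1cocc1[C@H](O)CC(C)=C | intermediate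
9 | dilithio derivative of 8 (lithium alkoxide on O8, lithium on furan C6; not isolated) | CC[Si](CC)(CC)OCc1coc([Li])c1[C@H](O[Li])CC(C)=C | intermediate
10 | (2R)-1-{3-[(1R)-1-hydroxy-3-methylbut-3-en-1-yl]-4-(triethylsilyloxymethyl)furan-2-yl}-2-methylhex-5-en-2-ol | CC[Si](CC)(CC)OCc1coc(C[C@@](O)(C)CCC=C)c1[C@H](O)CC(C)=C | intermediate
11 | 8-O-TBS ether of 10 | CC[Si](CC)(CC)OCc1coc(C[C@@](O)(C)CCC=C)c1[C@H](O[Si](C)(C)C(C)(C)C)CC(C)=C | intermediate
12 | (2R)-1-{3-[(1R)-1-(tert-butyldimethylsilyloxy)-3-methylbut-3-en-1-yl]-4-(hydroxymethyl)furan-2-yl}-2-methylhex-5-en-2-ol | OCc1coc(C[C@@](O)(C)CCC=C)c1[C@H](O[Si](C)(C)C(C)(C)C)CC(C)=C | intermediate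
13 | bis-diol from dihydroxylation of both terminal alkenes of 12 (new carbinol centres as mixtures; not isolated) | OCc1coc(C[C@@](O)(C)CCC(O)CO)c1[C@H](O[Si](C)(C)C(C)(C)C)CC(C)(O)CO | intermediate
14 | keto lactol: C1 lactol on O4 (anomers), C10 methyl ketone, 8-OTBS, 13-OH | OCc1coc(C[C@@]2(C)CCC(O)O2)c1[C@H](O[Si](C)(C)C(C)(C)C)CC(C)=O | intermediate
15 | furan-fused ten-membered α-ketol (C1 ketone, (10S) tertiary carbinol, free 4-OH; not isolated) | OCc1c2c(C[C@@](O)(C)CCC(=O)[C@@](C)(O)C[C@H]2O[Si](C)(C)C(C)(C)C)oc1 | intermediate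
16 | furan-fused (1S,4R,8R,10S) 1,4-epoxy hemiketal: 1-OH, 10-OH, 13-OH, 8-OTBS | OCc1c2c(C[C@@]3(C)CC[C@](O)(O3)[C@@](C)(O)C[C@H]2O[Si](C)(C)C(C)(C)C)oc1 | intermediate
17 | 1,10,13-tri-O-acetate of 16 (stereocentres as in 16; not isolated) | CC(=O)OCc1c2c(C[C@@]3(C)CC[C@](OC(C)=O)(O3)[C@@](C)(OC(C)=O)C[C@H]2O[Si](C)(C)C(C)(C)C)oc1 | intermediate
18 | 10,13-di-O-acetate of 16 (1-OH free) | CC(=O)OCc1c2c(C[C@@]3(C)CC[C@](O)(O3)[C@@](C)(OC(C)=O)C[C@H]2O[Si](C)(C)C(C)(C)C)oc1 | intermediate
19 | furan endoperoxide of 18 (O–O across C6 and C12; not isolated) | CC(=O)OCC1=C2C3(C[C@@]4(C)CC[C@](O)(O4)[C@@](C)(OC(C)=O)C[C@H]2O[Si](C)(C)C(C)(C)C)OOC1O3 | intermediate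
20 | 6-hydroxybutenolide (C12 lactone, C7=C11, C6 epimers) | CC(=O)OCC1=C2C(O)(C[C@@]3(C)CC[C@](O)(O3)[C@@](C)(OC(C)=O)C[C@H]2O[Si](C)(C)C(C)(C)C)OC1=O | intermediate
21 | C6 methanesulfonate of 20 (not isolated) | CC(=O)OCC1=C2C(OS(C)(=O)=O)(C[C@@]3(C)CC[C@](O)(O3)[C@@](C)(OC(C)=O)C[C@H]2O[Si](C)(C)C(C)(C)C)OC1=O | intermediate
22 | 8-O-TBS ether of the target, (5E)-ylidenebutenolide | CC(=O)OCC1=C2/C(=C\[C@@]3(C)CC[C@](O)(O3)[C@@](C)(OC(C)=O)C[C@H]2O[Si](C)(C)C(C)(C)C)OC1=O | intermediate
23 | CNP0203479.1, (1S,4R,5E,8R,10S)-10,13-diacetoxy-1,8-dihydroxy-1,4-epoxygermacra-5,7(11)-dien-12,6-olide | CC(=O)OCC1=C2/C(=C\[C@@]3(C)CC[C@](O)(O3)[C@@](C)(OC(C)=O)C[C@H]2O)OC1=O | target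

## Step count and risks

Total steps: 14. Longest linear sequence: 12 steps (5 → 23, steps 3–14); the epoxide arm (steps 1–2) joins in step 6.

Steps most likely to fail:

Step 10 (Proposed new method). The ring closure may lose to reversible intermolecular benzoin or aldol oligomerisation, the ten-membered transition state may be too strained for the weakly exergonic ketone addition, or facial selectivity at C10 may be poor. The fallback replaces umpolung by a reductive closure of the same bond and sets out from 14. SmI2 in THF at high dilution should couple the aldehyde (open form of the lactol) with the methyl ketone in an intramolecular keto–aldehyde pinacol reaction to give the ten-membered 1,10-diol F1, whose C10 epimers would have to be separated. Ac2O in pyridine at 0 °C should acetylate only the primary hydroxyl to give the 13-monoacetate F2. Dess–Martin periodinane should oxidise the remaining secondary C1 carbinol to the ketone, which closes onto O4 as the hemiketal 13-monoacetate F3. The conditions of step 11 (through 17) then return the material to the route at 18.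

Step 13. Sulfonylation and ionisation of the C1 hemiketal hydroxyl may compete with activation of the C6 pseudo-acid hydroxyl, or elimination may stall. The fallback protects C1 first and sets out from 18. Et3SiOTf with 2,6-lutidine should give the C1 triethylsilyl ketal F5. The conditions of step 12 give, through the endoperoxide F6, the hydroxybutenolide F7. MsCl with iPr2NEt, now usable in excess, gives through the C6 mesylate F8 the bis-silylated ylidenebutenolide F9. The aqueous HF of step 14 removes both silyl groups and the route is rejoined at 23.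

Step 11. Acetyl transfer may stop at the hemiketal oxygen, or the hemiketal may open with acylation of O4, so that the tertiary C10 hydroxyl stays free. The fallback delivers the acetyl group only to the O1/O10 pair and sets out from 16. Ac2O in pyridine at 0 °C gives the 13-monoacetate (compound F3 of the first fallback). Trimethyl orthoacetate with catalytic pyridinium tosylate ties O1 and O10 into the cyclic methyl orthoacetate F4. 80% aqueous acetic acid opens it with departure of the more acidic hemiketal oxygen, leaving the acetyl group on O10, and the route is rejoined at 18.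

## Further compounds

F1 | step 10 | furan-fused ten-membered 1,10-diol (C1 carbinol as mixture, 4-OH and 13-OH free, 8-OTBS) | OCc1c2c(C[C@@](O)(C)CCC(O)[C@@](C)(O)C[C@H]2O[Si](C)(C)C(C)(C)C)oc1
F2 | step 10 | 13-monoacetate of F1 | CC(=O)OCc1c2c(C[C@@](O)(C)CCC(O)[C@@](C)(O)C[C@H]2O[Si](C)(C)C(C)(C)C)oc1
F3 | step 10 | hemiketal 13-monoacetate (16 acetylated on O13 only) | CC(=O)OCc1c2c(C[C@@]3(C)CC[C@](O)(O3)[C@@](C)(O)C[C@H]2O[Si](C)(C)C(C)(C)C)oc1
F4 | step 11 | cyclic O1,O10 methyl orthoacetate of F3 | CC(=O)OCc1c2c(C[C@@]3(C)CC[C@@]4(O3)OC(C)(OC)O[C@@]4(C)C[C@H]2O[Si](C)(C)C(C)(C)C)oc1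
F5 | step 13 | C1 triethylsilyl ketal of 18 | CC(=O)OCc1c2c(C[C@@]3(C)CC[C@](O[Si](CC)(CC)CC)(O3)[C@@](C)(OC(C)=O)C[C@H]2O[Si](C)(C)C(C)(C)C)oc1
F6 | step 13 | furan endoperoxide of F5 | CC(=O)OCC1=C2C3(C[C@@]4(C)CC[C@](O[Si](CC)(CC)CC)(O4)[C@@](C)(OC(C)=O)C[C@H]2O[Si](C)(C)C(C)(C)C)OOC1O3
F7 | step 13 | 6-hydroxybutenolide from F6 | CC(=O)OCC1=C2C(O)(C[C@@]3(C)CC[C@](O[Si](CC)(CC)CC)(O3)[C@@](C)(OC(C)=O)C[C@H]2O[Si](C)(C)C(C)(C)C)OC1=O
F8 | step 13 | C6 methanesulfonate of F7 | CC(=O)OCC1=C2C(OS(C)(=O)=O)(C[C@@]3(C)CC[C@](O[Si](CC)(CC)CC)(O3)[C@@](C)(OC(C)=O)C[C@H]2O[Si](C)(C)C(C)(C)C)OC1=O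
F9 | step 13 | 1-O-triethylsilyl 8-O-tert-butyldimethylsilyl ether of 23 | CC(=O)OCC1=C2/C(=C\[C@@]3(C)CC[C@](O[Si](CC)(CC)CC)(O3)[C@@](C)(OC(C)=O)C[C@H]2O[Si](C)(C)C(C)(C)C)OC1=O
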